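The runs come from a simulation with constants of no real substance; the scatter is artificial.

1. Slowness was my way in. The new flask has far less free catalyst than substrate, so I asked what pace one catalyst keeps and froze that.

- grey: left-handed substrate 0.10 M; right-handed substrate 0.10 M; gas 41 mM (held); free catalyst 75 µM; run made earlier
- flask: left-handed substrate 0.10 M; gas 41 mM (held); free catalyst 50 µM; right-handed substrate 0.10 M; time 8.0 h
grey run (percent of the left-handed substrate and right-handed substrate together charged)

| time / h | left-handed substrate / % | right-handed substrate / % |
|---|---|---|
| 0.200 | 44 | 50 |
| 0.333 | 42 | 47 |
| 0.417 | 41 | 46 |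
| 0.667 | 39 | 45 |
| 1.00 | 33 | 35 |
| 1.50 | 23 | 32 |
| 2.50 | 13 | 20 |

(each reading ± 1.5 percentage points)
- free catalyst is single-handed; left-handed substrate and right-handed substrate are mirror images of each other, charged as a racemate, each of them at the stated concentration
- at the start none of partner is dissolved
- steps under discussion: free catalyst + left-handed substrate <-> catalyst intermediate A; partner + catalyst intermediate A -> free catalyst + left-handed product; left-handed substrate <-> right-handed substrate; gas <-> partner; free catalyst + right-handed substrate <-> catalyst intermediate B; partner -> decomposed reagent; partner + catalyst intermediate B -> free catalyst + right-handed product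
- an excess is below zero if the other one leads
- no earlier run changes the charge of free catalyst; that part of a forecast is a guess
1. part of the left-handed substrate and right-handed substrate charged together that has reacted at 8.0 h
2. excess of left-handed product over right-handed product in the product at 8.0 h
3. excess of right-handed substrate over left-handed substrate among what is left of the two at 8.0 h

2. Between the first and last grey readings, the two substrates together lost 61.0% of the charge. That gave N = 707 h⁻¹, the substrate turned per catalyst charged per hour: the turnover frequency. Carrying N to another catalyst charge is a guess, because no earlier run varies it.

3. First extreme: N stays frozen (zero order). The new flask then has a budget of 141% of its charge, more than the charge, so this extreme gives c = 100%.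

4. Second extreme: the rate follows the substrate (first order). The grey run gives k = 0.455 h⁻¹. Scaled by catalyst, this gives c = 91.2% for the new flask.

5. The grey substrates fell to 35.1% of the first reading, yet the last span's slope read 71.8% of the first span's, a larger share. So I placed c between the two extremes. This reckoning gives no excesses.

6. The forecast said c 98.5%, eP 1.1% and eS 70%, with “The product is nearly racemic”. Its c lies inside my bounds.

7. The new flask gave c 97.9%, above my lower bound, with eP 22.2% and eS 33.6%. The forecast's eP and the flask's part here: at 8.00 h the new flask held 59.8% left-handed product and 38.0% right-handed product, and the forward half-life of left-handed substrate by the step to right-handed substrate alone, 1.9 h, is short against the time. At 0.800 h, N gives 14.1% reacted; the new flask stood at 16.4%.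

    free catalyst + left-handed substrate ⇌ catalyst intermediate A (K = 16.0 L mol⁻¹, k = 7600 L mol⁻¹ min⁻¹)
    partner + catalyst intermediate A → free catalyst + left-handed product (k = 810 L mol⁻¹ min⁻¹)
    left-handed substrate ⇌ right-handed substrate (k = 0.00600 min⁻¹)
    gas ⇌ partner, rate k4*(csat - [partner]) (kL = 0.440 min⁻¹)
    free catalyst + right-handed substrate ⇌ catalyst intermediate B (K = 21.0 L mol⁻¹, k = 1000 L mol⁻¹ min⁻¹)
    partner → decomposed reagent (k = 0.0780 min⁻¹)
    partner + catalyst intermediate B → free catalyst + right-handed product (k = 360 L mol⁻¹ min⁻¹)

8. For the neighbour charged with 1.2 × 10⁻⁵ M of free catalyst, N gives 33.9% and the first-order extreme gives 44.2%. The computed neighbour reached 40.1%.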